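## Retrosynthetic overview
1. Hanultarin ⇒ cut the alkyl C–O bond of the ferulate ester, giving unprotected ferulic acid and unprotected (−)-secoisolariciresinol. A temporary cyclic orthoformate on the C2-symmetric 1,4-diol enforces mono-esterification.
2. (−)-Secoisolariciresinol ⇒ global hydride reduction of a C2-symmetric (R,R)-2,3-dibenzylsuccinyl bis-imide that carries aryl pivalates.
3. Bis-imide ⇒ oxidative homocoupling of one Evans imide enolate, which forms C8–C8' and sets both stereocentres.
4. Imide ⇒ dihydroferulic acid + (S)-4-isopropyloxazolidin-2-one + PivCl, with acid activation and phenol capping in one flask.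
5. Rings: the three arenes are bought. The only ring made is the transient 1,3-dioxepane of the last step, which is opened again in the same flask.

Assumption: 1 and 8 are bought (1 is also one hydrogenation away from 9), and a one-flask sequence with a single isolation counts as one step.

## Route

Step 1
Reactants: 1 dihydroferulic acid; 2 (S)-4-isopropyloxazolidin-2-one
Product: 4 (S)-4-isopropyl-3-[3-(3-methoxy-4-pivaloyloxyphenyl)propanoyl]oxazolidin-2-one, via mixed pivalic anhydride 3 (not isolated)
Conditions: PivCl (2.1 equiv), Et3N (3.5 equiv), THF, −10 to 0 °C, 2 h; then LiCl (1.1 equiv), 2 (1.0 equiv), rt, 12 h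
Reagents that add atoms: pivaloyl chloride, CC(C)(C)C(=O)Cl
Why: Mixed-anhydride N-acylation of an Evans oxazolidinone (PivCl/Et3N/LiCl protocol), in which one equivalent of PivCl activates the acid, the second caps the phenol as a hindered aryl pivalate, and the LiCl-activated oxazolidinone attacks only the unhindered acyl carbon; no new stereocentre is formed.

Step 2
Reactants: 4 (S)-4-isopropyl-3-[3-(3-methoxy-4-pivaloyloxyphenyl)propanoyl]oxazolidin-2-one (2 equiv)
Product: 6 (2R,3R)-2,3-bis(3-methoxy-4-pivaloyloxybenzyl)-1,4-bis[(S)-4-isopropyl-2-oxooxazolidin-3-yl]butane-1,4-dione, via lithium Z-enolate 5 (not isolated)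
Conditions: LDA (1.05 equiv), THF, −78 °C, 45 min; then CuCl2 (1.1 equiv), DMF/THF, −78 to 0 °C; crystallisation/chromatography
Reagents that add atoms: none
Why: Oxidative enolate homocoupling (Cu(II) single-electron oxidation of the chelated Z-enolate of an Evans imide), in which each α-carbon bonds on the face opposite its isopropyl group so that the two (S)-auxiliaries set both new centres as R (roughly 5:1 over the other diastereomers, which are removed), while the hindered aryl pivalate tolerates LDA at −78 °C.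

Step 3
Reactants: 6 (2R,3R)-bis-imide dipivalate
Product: 7 (−)-secoisolariciresinol
Conditions: LiAlH4 (6 equiv), THF, 0 °C to rt, 4 h; Rochelle salt/citric acid work-up (pH 5, cold)
Reagents that add atoms: none
Why: Reductive cleavage of N-acyl oxazolidinones and of aryl esters by hydride (LiAlH4 reduction) turns both imides into CH2OH and frees both phenols in one operation, and the α-centres keep their R configuration because the carbonyl intermediates are reduced faster than they enolise.

Step 4
Reactants: 7 (−)-secoisolariciresinol; 8 tris(2,2,2-trifluoroethyl) orthoformate; 9 (E)-ferulic acid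
Product: 13 hanultarin, via trifluoroethoxy dioxepane 10 (not isolated), via dioxepanyl ferulate 11 (not isolated), via formate ester 12 (not isolated)
Conditions: 8 (1.05 equiv), PPTS (5 mol%), MeCN, 50 °C, 2 h; then 9 (1.0 equiv), 100 °C (sealed tube), 16 h; then MeOH, KHCO3 (0.3 equiv), rt, 1 h
Reagents that add atoms: none
Why: Proposed new method: a traceless orthoformate template for self-limiting mono-esterification of a 1,4-diol with a free carboxylic acid, in which acid-catalysed orthoester exchange ties both primary oxygens of 7 (not the less basic phenols) into dioxepane 10, ferulic acid expels the last and best leaving trifluoroethoxy group to give 11 in equilibrium with its 1,3-dioxepan-2-ylium ferulate ion pair, and the carboxylate opens the cation by SN2 at one of the two homotopic OCH2 carbons (an acyl shift within 11 would give the same 12), so that the ester C–O bond forms while the second oxygen leaves as a formate, no diester can form, no free hydroxyl ever sits next to a leaving group (no tetrahydrofuran), CF3CH2 cannot be transferred (no alkyl ferulate), C8/C8' are untouched, and the formate falls off on mild methanolysis; the closest known reaction types are esterification of carboxylic acids with trialkyl orthoesters, Prévost-type opening of 1,3-dioxolan-2-ylium ions by carboxylates, and mono-acylation of diols by hydrolysis of cyclic orthoesters.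

## Compound list
1 | dihydroferulic acid = 3-(4-hydroxy-3-methoxyphenyl)propanoic acid | COc1cc(CCC(=O)O)ccc1O | starting material
2 | (S)-4-isopropyloxazolidin-2-one | CC(C)[C@H]1COC(=O)N1 | starting material
3 | 3-(3-methoxy-4-pivaloyloxyphenyl)propanoic pivalic anhydride | COc1cc(CCC(=O)OC(=O)C(C)(C)C)ccc1OC(=O)C(C)(C)C | intermediate
4 | (S)-4-isopropyl-3-[3-(3-methoxy-4-pivaloyloxyphenyl)propanoyl]oxazolidin-2-one | COc1cc(CCC(=O)N2[C@@H](C(C)C)COC2=O)ccc1OC(=O)C(C)(C)C | intermediate
5 | lithium (Z)-enolate of 4 | COc1cc(C/C=C(\O[Li])N2[C@@H](C(C)C)COC2=O)ccc1OC(=O)C(C)(C)C | intermediate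
6 | (2R,3R)-2,3-bis(3-methoxy-4-pivaloyloxybenzyl)-1,4-bis[(S)-4-isopropyl-2-oxooxazolidin-3-yl]butane-1,4-dione | O=C(N1[C@@H](C(C)C)COC1=O)[C@H](Cc1ccc(OC(=O)C(C)(C)C)c(OC)c1)[C@@H](Cc1ccc(OC(=O)C(C)(C)C)c(OC)c1)C(=O)N1[C@@H](C(C)C)COC1=O | intermediate
7 | (−)-secoisolariciresinol = (2R,3R)-2,3-bis(4-hydroxy-3-methoxybenzyl)butane-1,4-diol | OC[C@H](Cc1ccc(O)c(OC)c1)[C@H](CO)Cc1ccc(O)c(OC)c1 | intermediate
8 | tris(2,2,2-trifluoroethyl) orthoformate | FC(F)(F)COC(OCC(F)(F)F)OCC(F)(F)F | starting material
9 | (E)-ferulic acid | COc1cc(/C=C/C(=O)O)ccc1O | starting material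
10 | (5R,6R)-5,6-bis(4-hydroxy-3-methoxybenzyl)-2-(2,2,2-trifluoroethoxy)-1,3-dioxepane (C2 is not stereogenic) | FC(F)(F)COC1OC[C@H](Cc2ccc(O)c(OC)c2)[C@H](CO1)Cc1ccc(O)c(OC)c1 | intermediate
11 | (5R,6R)-5,6-bis(4-hydroxy-3-methoxybenzyl)-1,3-dioxepan-2-yl (E)-ferulate | COc1cc(/C=C/C(=O)OC2OC[C@H](Cc3ccc(O)c(OC)c3)[C@H](CO2)Cc2ccc(O)c(OC)c2)ccc1O | intermediate
12 | (2R,3R)-4-formyloxy-2,3-bis(4-hydroxy-3-methoxybenzyl)butyl (E)-ferulate | COc1cc(/C=C/C(=O)OC[C@H](Cc2ccc(O)c(OC)c2)[C@H](COC=O)Cc2ccc(O)c(OC)c2)ccc1O | intermediate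
13 | hanultarin = (2R,3R)-4-hydroxy-2,3-bis(4-hydroxy-3-methoxybenzyl)butyl (E)-ferulate | COc1cc(/C=C/C(=O)OC[C@H](Cc2ccc(O)c(OC)c2)[C@H](CO)Cc2ccc(O)c(OC)c2)ccc1O | target

## Count and risks
Total steps: 4. Longest linear sequence: 4 (1 → 4 → 6 → 7 → 13).

**Step 4 (the new step).**
- Risks: exchange on the electron-poor orthoformate may be sluggish. The SN2 opening at the β-branched OCH2 may be too slow at 100 °C. The cation may be intercepted by a phenol or an arene.
- Fallback (known chemistry): it sets out from 7 and 9 and comes back at 13.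
- Ac2O in cold aqueous NaOH acetylates only the two phenoxides of 7 and gives secoisolariciresinol 4,4'-di-O-acetate F1.
- 9 with Ac2O/pyridine gives (E)-4-O-acetylferulic acid F2.
- Steglich esterification (EDC, cat. DMAP, CH2Cl2, 0 °C) of F2 with a two-fold excess of the diol gives hanultarin tri-O-acetate F3, and the surplus diol is recovered and recycled.
- Pyrrolidine in EtOH at rt aminolyses the three aryl acetates, leaves the alkyl cinnamate intact, and gives 13.

**Step 2.**
- Risks: the yield and diastereomer ratio are only moderate. α-Chlorination by CuCl2 or attack of the enolate on the pivalate could lower the yield further.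
- Fallback: it builds the two centres one after the other. It sets out from 4 and comes back at 7.
- NaHMDS, then tert-butyl bromoacetate (Evans alkylation), gives tert-butyl (R)-3-[(S)-4-isopropyl-2-oxooxazolidine-3-carbonyl]-4-(3-methoxy-4-pivaloyloxyphenyl)butanoate F4.
- LiBH4/MeOH at 0 °C removes the auxiliary and gives tert-butyl (R)-3-(hydroxymethyl)-4-(3-methoxy-4-pivaloyloxyphenyl)butanoate F5.
- TFA closes this to (R)-4-(3-methoxy-4-pivaloyloxybenzyl)dihydrofuran-2(3H)-one F6.
- PBr3 on commercial 4-benzyloxy-3-methoxybenzyl alcohol gives 4-benzyloxy-3-methoxybenzyl bromide F7.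
- LiHMDS at −78 °C alkylates the lactone with this bromide anti to the C4 substituent and gives (3R,4R)-3-(4-benzyloxy-3-methoxybenzyl)-4-(3-methoxy-4-pivaloyloxybenzyl)dihydrofuran-2(3H)-one F8.
- LiAlH4 opens the lactone, cleaves the pivalate, and gives (2R,3R)-2-(4-benzyloxy-3-methoxybenzyl)-3-(4-hydroxy-3-methoxybenzyl)butane-1,4-diol F9.
- H2 over Pd/C gives 7.

**Step 3.**
- Risk: hydride may attack the ring carbonyl of the hindered imides. This gives ring-opened amides, and material and auxiliary are lost.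
- Fallback: hydrolysis first, then borane reduction. It sets out from 6 and comes back at 7.
- LiOH/H2O2 in THF/H2O (0 °C to rt, excess LiOH) cleaves both auxiliaries at the exocyclic carbonyl and both pivalates, giving (2R,3R)-2,3-bis(4-hydroxy-3-methoxybenzyl)succinic acid F10.
- Excess BH3·THF reduces this diacid to 7.

## Further compounds
F1 | step 4 | secoisolariciresinol 4,4'-di-O-acetate | OC[C@H](Cc1ccc(OC(C)=O)c(OC)c1)[C@H](CO)Cc1ccc(OC(C)=O)c(OC)c1
F2 | step 4 | (E)-4-O-acetylferulic acid | COc1cc(/C=C/C(=O)O)ccc1OC(C)=O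
F3 | step 4 | hanultarin tri-O-acetate | COc1cc(/C=C/C(=O)OC[C@H](Cc2ccc(OC(C)=O)c(OC)c2)[C@H](CO)Cc2ccc(OC(C)=O)c(OC)c2)ccc1OC(C)=O
F4 | step 2 | tert-butyl (R)-3-[(S)-4-isopropyl-2-oxooxazolidine-3-carbonyl]-4-(3-methoxy-4-pivaloyloxyphenyl)butanoate | O=C(N1[C@@H](C(C)C)COC1=O)[C@H](Cc1ccc(OC(=O)C(C)(C)C)c(OC)c1)CC(=O)OC(C)(C)C
F5 | step 2 | tert-butyl (R)-3-(hydroxymethyl)-4-(3-methoxy-4-pivaloyloxyphenyl)butanoate | OC[C@H](Cc1ccc(OC(=O)C(C)(C)C)c(OC)c1)CC(=O)OC(C)(C)C
F6 | step 2 | (R)-4-(3-methoxy-4-pivaloyloxybenzyl)dihydrofuran-2(3H)-one | O=C1C[C@@H](Cc2ccc(OC(=O)C(C)(C)C)c(OC)c2)CO1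
F7 | step 2 | 4-benzyloxy-3-methoxybenzyl bromide | COc1cc(CBr)ccc1OCc1ccccc1
F8 | step 2 | (3R,4R)-3-(4-benzyloxy-3-methoxybenzyl)-4-(3-methoxy-4-pivaloyloxybenzyl)dihydrofuran-2(3H)-one | O=C1OC[C@H](Cc2ccc(OC(=O)C(C)(C)C)c(OC)c2)[C@H]1Cc1ccc(OCc2ccccc2)c(OC)c1
F9 | step 2 | (2R,3R)-2-(4-benzyloxy-3-methoxybenzyl)-3-(4-hydroxy-3-methoxybenzyl)butane-1,4-diol | OC[C@H](Cc1ccc(O)c(OC)c1)[C@H](CO)Cc1ccc(OCc2ccccc2)c(OC)c1
F10 | step 3 | (2R,3R)-2,3-bis(4-hydroxy-3-methoxybenzyl)succinic acid | OC(=O)[C@H](Cc1ccc(O)c(OC)c1)[C@@H](Cc1ccc(O)c(OC)c1)C(=O)O
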